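**Retrosynthetic overview**

1. The target is read as the (2S,3S,2''R,3''S) 3,3''-biflavanone, 2,3-cis in the 4-methoxyphenyl half and 2'',3''-trans in the 4-hydroxyphenyl half. The strategy rests on ring A of each half (C4a, C5, C6, C7, C8, C8a): a benzene ring fused at C4a–C8a to pyranone ring C and oxygenated at C5 and C7, the pattern left when a 1,1,3-trioxygenated butadiene adds across a C4a=C8a enone and aromatises.
2. Last disconnection: C4a–C5 and C8–C8a in both halves at once, giving two equivalents of 1,1-dimethoxy-3-trimethylsilyloxybutadiene and a 3,3'-linked bis(5-bromo-2-aryl-2,3-dihydro-4H-pyran-4-one). The bromine supplies the arene oxidation level.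
3. Both rings C are closed together (O1–C6 in each) from a bis-ynone diol, made by opening a cis-fused 2,6-diaryl-3,7-dioxabicyclo[3.3.0]octane-4,8-dione with two acetylides. This bislactone (exo 4-methoxyphenyl, endo 4-benzyloxyphenyl) stores C2, C3, C3'' and C2''.
4. The bislactone comes from a succinate core by two auxiliary-controlled aldols: a MgCl2-catalysed anti-aldol with 4-benzyloxybenzaldehyde (trans half), then a boron syn-aldol with 4-methoxybenzaldehyde (cis half).
5. Ring order: two lactone rings (template), two rings C, two rings A. BCl3 then frees 5-OH, 5''-OH and 4'''-OH while 4'-OMe stays.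

Key step: step 14

Remark: unprimed locants belong to the 4-methoxyphenyl flavanone unit and doubly primed locants to the 4-hydroxyphenyl unit; the bis-ynone diol from the bislactone opening is drawn as its open-chain tautomer, although it should exist largely as the bis-lactol.

Remark: the choice of the (R)-auxiliary in step 2 assumes the facial sense derived for the MgCl2-catalysed oxazolidinone anti-aldol from its chelated enolate model.

Remark: in steps 8 and 14 two molecules of the numbered reactant (18 and 28) enter the product; the second molecule is entered on the line "Reagents that add atoms" so that the atom balance of each step is explicit.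

**Route**

Step 1
Reactants: 1 pent-4-enoyl chloride; 2 (R)-4-benzyl-1,3-oxazolidin-2-one
Product: 3 (R)-4-benzyl-3-(pent-4-enoyl)-1,3-oxazolidin-2-one
Conditions: n-BuLi, THF, −78 °C; then 1, −78 to 0 °C
Reagents that add atoms: none
Why: N-acylation of the lithiated oxazolidinone by the acid chloride (standard imide formation); no stereocentre is formed.

Step 2
Reactants: 3 (R)-4-benzyl-3-(pent-4-enoyl)-1,3-oxazolidin-2-one; 4 4-(benzyloxy)benzaldehyde
Product: 6 (R)-4-benzyl-3-{(2S)-2-[(R)-[4-(benzyloxy)phenyl](hydroxy)methyl]pent-4-enoyl}-1,3-oxazolidin-2-one, via trimethylsilyl ether 5 (not isolated)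
Conditions: MgCl2 (0.1 equiv), Et3N, TMSCl, EtOAc, rt; then TFA, MeOH
Reagents that add atoms: none
Why: Evans magnesium-halide-catalysed anti-aldol, in which the Mg-chelated Z-enolate should react through a boat-like transition state on the face opposite the auxiliary benzyl group and silylation drives turnover, setting the future C3'' (S) and C2'' (R) of the trans half.

Step 3
Reactants: 6 anti-aldol alcohol
Product: 7 (R)-4-benzyl-3-{(2S)-2-[(R)-[4-(benzyloxy)phenyl][(tert-butyldimethylsilyl)oxy]methyl]pent-4-enoyl}-1,3-oxazolidin-2-one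
Conditions: TBSOTf, 2,6-lutidine, CH2Cl2, −78 to 0 °C
Reagents that add atoms: tert-butyldimethylsilyl trifluoromethanesulfonate, CC(C)(C)[Si](C)(C)OS(=O)(=O)C(F)(F)F
Why: Silylation of the secondary benzylic alcohol; the TBS ether keeps this hydroxyl from lactonising onto the carboxyl made next and should survive the oxidation and both enolisation steps.

Step 4
Reactants: 7 silyl ether
Product: 9 (3S,4R)-3-{[(R)-4-benzyl-2-oxo-1,3-oxazolidin-3-yl]carbonyl}-4-[4-(benzyloxy)phenyl]-4-[(tert-butyldimethylsilyl)oxy]butanoic acid, via aldehyde 8 (not isolated)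
Conditions: O3, CH2Cl2, −78 °C; Me2S; then NaClO2, NaH2PO4, 2-methyl-2-butene, t-BuOH/H2O, 0 °C
Reagents that add atoms: ozone, O=[O+][O-]; sodium chlorite, [Na+].[O-]Cl=O
Why: Ozonolysis of the terminal alkene followed by Pinnick oxidation turns the allyl group into the acetic acid arm of a succinate under neutral to weakly acidic conditions that should not touch the α-centre.

Step 5
Reactants: 9 succinate half acid; 10 (S)-4-benzyl-1,3-oxazolidin-2-one
Product: 12 (S)-4-benzyl-3-[(3S,4R)-3-{[(R)-4-benzyl-2-oxo-1,3-oxazolidin-3-yl]carbonyl}-4-[4-(benzyloxy)phenyl]-4-[(tert-butyldimethylsilyl)oxy]butanoyl]-1,3-oxazolidin-2-one, via mixed pivalic anhydride 11 (not isolated)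
Conditions: PivCl, Et3N, THF, −20 °C; then 10, LiCl, −20 °C to rt
Reagents that add atoms: none
Why: Mixed-anhydride N-acylation of the oxazolidinone under the mild LiCl/Et3N protocol, which should leave the hindered first imide and its α-centre untouched.

Step 6
Reactants: 12 bis-imide; 13 4-methoxybenzaldehyde
Product: 14 (S)-4-benzyl-3-[(2S,3S,4R)-3-{[(R)-4-benzyl-2-oxo-1,3-oxazolidin-3-yl]carbonyl}-4-[4-(benzyloxy)phenyl]-4-[(tert-butyldimethylsilyl)oxy]-2-[(S)-hydroxy(4-methoxyphenyl)methyl]butanoyl]-1,3-oxazolidin-2-one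
Conditions: Bu2BOTf, i-Pr2NEt, CH2Cl2, −78 to 0 °C; then 13, −78 to 0 °C; H2O2, pH 7 buffer, MeOH, 0 °C
Reagents that add atoms: none
Why: Evans boron syn-aldol, in which only the CH2 of the new imide can form the Z-boron enolate and the Zimmerman–Traxler chair under control of the (S)-auxiliary should set C3 (S) and C2 (S) of the cis half, reagent control overriding the neighbouring centre.

Step 7
Reactants: 14 syn-aldol adduct
Product: 17 (1S,2S,5S,6R)-6-[4-(benzyloxy)phenyl]-2-(4-methoxyphenyl)-3,7-dioxabicyclo[3.3.0]octane-4,8-dione, via diol bis-imide 15 (not isolated), via hydroxy lactone imide 16 (not isolated)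
Conditions: HF·pyridine, THF, 0 °C to rt; then Et3N, DMAP (cat.), CH2Cl2, rt
Reagents that add atoms: none
Why: Desilylation followed by two intramolecular acyl transfers (5-exo-trig lactonisations, each benzylic hydroxyl attacking the imide carbonyl of the other half and expelling its oxazolidinone) should give the cis-fused bislactone, which can only form from the correct C3/C3'' relationship and locks both α-centres against epimerisation.

Step 8
Reactants: 17 bislactone; 18 ethynyltrimethylsilane (2 equiv)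
Product: 19 (4S,5S)-5-[(R)-[4-(benzyloxy)phenyl](hydroxy)methyl]-4-[(S)-hydroxy(4-methoxyphenyl)methyl]-1,8-bis(trimethylsilyl)octa-1,7-diyne-3,6-dione
Conditions: 18 (2.5 equiv), n-BuLi (2.4 equiv), THF, −78 °C; then 17, −78 °C; AcOH quench at −78 °C
Reagents that add atoms: ethynyltrimethylsilane (the second equivalent of 18), C#C[Si](C)(C)C
Why: Two lithium (trimethylsilyl)acetylide units add, one to each lactone carbonyl, and each addition should stop at the lithium lactolate at −78 °C (known lactone-to-ynone opening), while the ring-fusion hydrogens cannot epimerise as long as the bicycle is intact.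

Step 9
Reactants: 19 bis(silyl ynone) diol
Product: 21 (2S,2'R,3S,3'S)-2'-[4-(benzyloxy)phenyl]-2-(4-methoxyphenyl)-2,2',3,3'-tetrahydro-4H,4'H-[3,3'-bipyran]-4,4'-dione, via bis-enaminone 20 (not isolated)
Conditions: Et2NH, MeOH, 0 °C to rt; then TFA, CH2Cl2, 0 °C
Reagents that add atoms: none
Why: Methanolysis of the alkynylsilanes and conjugate addition of diethylamine to the ring-opened ynones should give vinylogous amides, and on acidification each β-hydroxyl displaces the amine by 6-endo addition–elimination (the known β-hydroxy ynone to 2,3-dihydro-4H-pyran-4-one cyclisation), closing both rings C without touching the four stereocentres.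

Step 10
Reactants: 21 bis(dihydropyranone)
Product: 22 (2S,2'R,3S,3'S)-2'-[4-(benzyloxy)phenyl]-5,5'-dibromo-2-(4-methoxyphenyl)-2,2',3,3'-tetrahydro-4H,4'H-[3,3'-bipyran]-4,4'-dione
Conditions: NBS (2.1 equiv), CH2Cl2, 0 °C, dark
Reagents that add atoms: N-bromosuccinimide, O=C1CCC(=O)N1Br
Why: Electrophilic α-bromination of the vinylogous ester, where the enol-ether carbon C5 of each ring is far more nucleophilic than the aryl ethers and loss of the C5 proton restores the enone.

Step 11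
Reactants: 23 acetyl chloride; 24 1,1-dichloroethene
Product: 26 4,4-dichlorobut-3-en-2-one, via trichloro ketone 25 (not isolated)
Conditions: AlCl3, CH2Cl2, 0 °C to rt; then Et3N, Et2O, 0 °C
Reagents that add atoms: none
Why: Lewis acid-mediated addition of the acyl chloride across the electron-rich alkene (aliphatic Friedel–Crafts acylation) followed by E1cB loss of HCl.

Step 12
Reactants: 26 4,4-dichlorobut-3-en-2-one
Product: 27 4,4-dimethoxybut-3-en-2-one
Conditions: NaOMe (2.2 equiv), MeOH, 0 °C to rt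
Reagents that add atoms: sodium methoxide, [Na+].[O-]C
Why: Two successive addition–elimination substitutions of the vinylic chlorides at the β-carbon of the enone give the acylketene acetal.

Step 13
Reactants: 27 4,4-dimethoxybut-3-en-2-one
Product: 28 1,1-dimethoxy-3-(trimethylsilyloxy)buta-1,3-diene
Conditions: TMSCl, Et3N, ZnCl2 (cat.), Et2O, rt
Reagents that add atoms: chlorotrimethylsilane, C[Si](C)(C)Cl
Why: Silyl enol ether formation at the methyl group of the ketone (as in the preparation of Danishefsky-type dienes) gives the ketene acetal diene.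

Step 14
Reactants: 22 bis(5-bromodihydropyranone); 28 1,1-dimethoxy-3-(trimethylsilyloxy)buta-1,3-diene (2 equiv)
Product: 30 (2S,3S)-3-[(2R,3S)-2-[4-(benzyloxy)phenyl]-7-hydroxy-5-methoxy-4-oxochroman-3-yl]-7-hydroxy-5-methoxy-2-(4-methoxyphenyl)chroman-4-one, via bis-cycloadduct 29 (not isolated)
Conditions: 28 (6 equiv), TMSOTf (0.3 equiv), 2,6-di-tert-butylpyridine, CH2Cl2, −78 to −20 °C; then Et3N, 0 °C to rt; then 1 M HCl, THF, 0 °C
Reagents that add atoms: 1,1-dimethoxy-3-(trimethylsilyloxy)buta-1,3-diene (the second equivalent of 28), COC(OC)=CC(=C)O[Si](C)(C)C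
Why: Proposed new method: catalytic TMSOTf should turn each 5-bromo vinylogous ester into a 4-silyloxypyranylium ion whose C6 (future C8a) is attacked by the nucleophilic CH2 terminus of the ketene acetal diene (vinylogous Mukaiyama–Michael addition, C8–C8a), after which the α-bromo silyl enol ether closes onto the silyl-activated acylketene acetal carbon (C4a–C5), so that each ring A is closed by a stepwise formal [4+2] cycloaddition whose second bond forms in a 6-endo-trig Mukaiyama–Michael closure. Ionisation of the C5 ketal with loss of methanol, triethylamine-induced loss of HBr across C4a–C8a and hydrolysis of the aryl silyl ether should then give the two 5-methoxy-7-hydroxy arenes. The closest known reaction types are the Brassard benzannulation of halogenated quinones with this diene and the silyl triflate-promoted Mukaiyama–Michael addition of silyl ketene acetals and silyloxydienes to 2,3-dihydro-4H-pyran-4-ones and 4-silyloxybenzopyrylium ions, neither of which has been carried through to an eliminative aromatisation on a monocyclic 5-bromodihydropyranone. No lasting stereocentre is created, because the transient centres C4a and C8a become aromatic, and C2, C3, C3'' and C2'' should be preserved since nothing more basic than a trialkylamine is present and the C7 silyl enol ether is kept until HBr is lost, which blocks retro-oxa-Michael expulsion of O1. The required regiochemistry (CH2 terminus to C8a, acetal carbon to C4a) follows from the matched polarity of the diene and the β-alkoxy enone, and the bromine at C4a provides the leaving group that sets the arene oxidation level without an oxidant.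

Step 15
Reactants: 30 di-O-methyl benzyl ether
Product: 31 (2S,3S)-3-[(2R,3S)-5,7-dihydroxy-2-(4-hydroxyphenyl)-4-oxochroman-3-yl]-5,7-dihydroxy-2-(4-methoxyphenyl)chroman-4-one (CNP0196568.4)
Conditions: BCl3, pentamethylbenzene, CH2Cl2, −78 to 0 °C
Reagents that add atoms: none
Why: Chelation-assisted Lewis acid ether cleavage, in which BCl3 bound to each C4 carbonyl removes the peri 5-methoxy groups and cleaves the aryl benzyl ether (benzyl cation trapped by pentamethylbenzene), while the non-chelated 4'-methoxy group should survive at or below 0 °C.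

**Compound list**

1 | pent-4-enoyl chloride | C=CCCC(Cl)=O | starting material
2 | (R)-4-benzyl-1,3-oxazolidin-2-one | O=C1OC[C@@H](Cc2ccccc2)N1 | starting material
3 | (R)-4-benzyl-3-(pent-4-enoyl)-1,3-oxazolidin-2-one | C=CCCC(=O)N1[C@H](Cc2ccccc2)COC1=O | intermediate
4 | 4-(benzyloxy)benzaldehyde | O=Cc1ccc(OCc2ccccc2)cc1 | starting material
5 | (R)-4-benzyl-3-{(2S)-2-[(R)-[4-(benzyloxy)phenyl](trimethylsilyloxy)methyl]pent-4-enoyl}-1,3-oxazolidin-2-one | C=CC[C@@H]([C@@H](O[Si](C)(C)C)c1ccc(OCc2ccccc2)cc1)C(=O)N1[C@H](Cc2ccccc2)COC1=O | intermediate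
6 | (R)-4-benzyl-3-{(2S)-2-[(R)-[4-(benzyloxy)phenyl](hydroxy)methyl]pent-4-enoyl}-1,3-oxazolidin-2-one | C=CC[C@@H]([C@@H](O)c1ccc(OCc2ccccc2)cc1)C(=O)N1[C@H](Cc2ccccc2)COC1=O | intermediate
7 | (R)-4-benzyl-3-{(2S)-2-[(R)-[4-(benzyloxy)phenyl][(tert-butyldimethylsilyl)oxy]methyl]pent-4-enoyl}-1,3-oxazolidin-2-one | C=CC[C@@H]([C@@H](O[Si](C)(C)C(C)(C)C)c1ccc(OCc2ccccc2)cc1)C(=O)N1[C@H](Cc2ccccc2)COC1=O | intermediate
8 | (R)-4-benzyl-3-{(2S)-2-[(R)-[4-(benzyloxy)phenyl][(tert-butyldimethylsilyl)oxy]methyl]-4-oxobutanoyl}-1,3-oxazolidin-2-one | O=CC[C@@H]([C@@H](O[Si](C)(C)C(C)(C)C)c1ccc(OCc2ccccc2)cc1)C(=O)N1[C@H](Cc2ccccc2)COC1=O | intermediate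
9 | (3S,4R)-3-{[(R)-4-benzyl-2-oxo-1,3-oxazolidin-3-yl]carbonyl}-4-[4-(benzyloxy)phenyl]-4-[(tert-butyldimethylsilyl)oxy]butanoic acid | OC(=O)C[C@@H]([C@@H](O[Si](C)(C)C(C)(C)C)c1ccc(OCc2ccccc2)cc1)C(=O)N1[C@H](Cc2ccccc2)COC1=O | intermediate
10 | (S)-4-benzyl-1,3-oxazolidin-2-one | O=C1OC[C@H](Cc2ccccc2)N1 | starting material
11 | mixed anhydride of 9 with pivalic acid | CC(C)(C)C(=O)OC(=O)C[C@@H]([C@@H](O[Si](C)(C)C(C)(C)C)c1ccc(OCc2ccccc2)cc1)C(=O)N1[C@H](Cc2ccccc2)COC1=O | intermediate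
12 | (S)-4-benzyl-3-[(3S,4R)-3-{[(R)-4-benzyl-2-oxo-1,3-oxazolidin-3-yl]carbonyl}-4-[4-(benzyloxy)phenyl]-4-[(tert-butyldimethylsilyl)oxy]butanoyl]-1,3-oxazolidin-2-one | O=C(C[C@@H]([C@@H](O[Si](C)(C)C(C)(C)C)c1ccc(OCc2ccccc2)cc1)C(=O)N1[C@H](Cc2ccccc2)COC1=O)N1[C@@H](Cc2ccccc2)COC1=O | intermediate
13 | 4-methoxybenzaldehyde | COc1ccc(C=O)cc1 | starting material
14 | (S)-4-benzyl-3-[(2S,3S,4R)-3-{[(R)-4-benzyl-2-oxo-1,3-oxazolidin-3-yl]carbonyl}-4-[4-(benzyloxy)phenyl]-4-[(tert-butyldimethylsilyl)oxy]-2-[(S)-hydroxy(4-methoxyphenyl)methyl]butanoyl]-1,3-oxazolidin-2-one | COc1ccc([C@@H](O)[C@@H](C(=O)N2[C@@H](Cc3ccccc3)COC2=O)[C@@H]([C@@H](O[Si](C)(C)C(C)(C)C)c2ccc(OCc3ccccc3)cc2)C(=O)N2[C@H](Cc3ccccc3)COC2=O)cc1 | intermediate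
15 | desilylated 14: (2S,3S,4R)-configured diol bis-imide with free hydroxyl at C4 | COc1ccc([C@@H](O)[C@@H](C(=O)N2[C@@H](Cc3ccccc3)COC2=O)[C@@H]([C@@H](O)c2ccc(OCc3ccccc3)cc2)C(=O)N2[C@H](Cc3ccccc3)COC2=O)cc1 | intermediate
16 | (S)-4-benzyl-3-{[(2S,3S,4S)-4-[(R)-[4-(benzyloxy)phenyl](hydroxy)methyl]-2-(4-methoxyphenyl)-5-oxotetrahydrofuran-3-yl]carbonyl}-1,3-oxazolidin-2-one | COc1ccc([C@H]2OC(=O)[C@H]([C@@H](O)c3ccc(OCc4ccccc4)cc3)[C@@H]2C(=O)N2[C@@H](Cc3ccccc3)COC2=O)cc1 | intermediate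
17 | (1S,2S,5S,6R)-6-[4-(benzyloxy)phenyl]-2-(4-methoxyphenyl)-3,7-dioxabicyclo[3.3.0]octane-4,8-dione (cis-fused; 4-methoxyphenyl exo, 4-benzyloxyphenyl endo) | COc1ccc([C@H]2OC(=O)[C@@H]3[C@H](c4ccc(OCc5ccccc5)cc4)OC(=O)[C@H]23)cc1 | intermediate
18 | ethynyltrimethylsilane | C#C[Si](C)(C)C | starting material
19 | (4S,5S)-5-[(R)-[4-(benzyloxy)phenyl](hydroxy)methyl]-4-[(S)-hydroxy(4-methoxyphenyl)methyl]-1,8-bis(trimethylsilyl)octa-1,7-diyne-3,6-dione | COc1ccc([C@@H](O)[C@@H](C(=O)C#C[Si](C)(C)C)[C@@H]([C@@H](O)c2ccc(OCc3ccccc3)cc2)C(=O)C#C[Si](C)(C)C)cc1 | intermediate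
20 | (1E,4S,5S,7E)-5-[(R)-[4-(benzyloxy)phenyl](hydroxy)methyl]-1,8-bis(diethylamino)-4-[(S)-hydroxy(4-methoxyphenyl)methyl]octa-1,7-diene-3,6-dione | COc1ccc([C@@H](O)[C@@H](C(=O)/C=C/N(CC)CC)[C@@H]([C@@H](O)c2ccc(OCc3ccccc3)cc2)C(=O)/C=C/N(CC)CC)cc1 | intermediate
21 | (2S,2'R,3S,3'S)-2'-[4-(benzyloxy)phenyl]-2-(4-methoxyphenyl)-2,2',3,3'-tetrahydro-4H,4'H-[3,3'-bipyran]-4,4'-dione | COc1ccc([C@H]2OC=CC(=O)[C@H]2[C@@H]2C(=O)C=CO[C@H]2c2ccc(OCc3ccccc3)cc2)cc1 | intermediate
22 | (2S,2'R,3S,3'S)-2'-[4-(benzyloxy)phenyl]-5,5'-dibromo-2-(4-methoxyphenyl)-2,2',3,3'-tetrahydro-4H,4'H-[3,3'-bipyran]-4,4'-dione | COc1ccc([C@H]2OC=C(Br)C(=O)[C@H]2[C@@H]2C(=O)C(Br)=CO[C@H]2c2ccc(OCc3ccccc3)cc2)cc1 | intermediate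
23 | acetyl chloride | CC(Cl)=O | starting material
24 | 1,1-dichloroethene | C=C(Cl)Cl | starting material
25 | 4,4,4-trichlorobutan-2-one | CC(=O)CC(Cl)(Cl)Cl | intermediate
26 | 4,4-dichlorobut-3-en-2-one | CC(=O)C=C(Cl)Cl | intermediate
27 | 4,4-dimethoxybut-3-en-2-one | CC(=O)C=C(OC)OC | intermediate
28 | 1,1-dimethoxy-3-(trimethylsilyloxy)buta-1,3-diene | COC(OC)=CC(=C)O[Si](C)(C)C | intermediate
29 | 3,3''-linked bis[4a-bromo-5,5-dimethoxy-7-(trimethylsilyloxy)-4a,5,8,8a-tetrahydrochroman-4-one] carrying the 2-(4-methoxyphenyl) and 2''-(4-benzyloxyphenyl) groups (ring-fusion centres undefined) | COc1ccc([C@H]2OC3CC(O[Si](C)(C)C)=CC(OC)(OC)C3(Br)C(=O)[C@H]2[C@@H]2C(=O)C3(Br)C(OC)(OC)C=C(O[Si](C)(C)C)CC3O[C@H]2c2ccc(OCc3ccccc3)cc2)cc1 | intermediate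
30 | (2S,3S)-3-[(2R,3S)-2-[4-(benzyloxy)phenyl]-7-hydroxy-5-methoxy-4-oxochroman-3-yl]-7-hydroxy-5-methoxy-2-(4-methoxyphenyl)chroman-4-one | COc1ccc([C@H]2Oc3cc(O)cc(OC)c3C(=O)[C@H]2[C@@H]2C(=O)c3c(OC)cc(O)cc3O[C@H]2c2ccc(OCc4ccccc4)cc2)cc1 | intermediate
31 | (2S,3S)-3-[(2R,3S)-5,7-dihydroxy-2-(4-hydroxyphenyl)-4-oxochroman-3-yl]-5,7-dihydroxy-2-(4-methoxyphenyl)chroman-4-one | COc1ccc([C@H]2Oc3cc(O)cc(O)c3C(=O)[C@H]2[C@@H]2C(=O)c3c(O)cc(O)cc3O[C@H]2c2ccc(O)cc2)cc1 | target

**Totals**

Total step count: 15. Longest linear sequence: 12 steps (steps 1–10, 14, 15).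

**Steps most likely to fail**

1. Step 14. After the first Michael addition the second C–C bond may not form, so the adduct could be diverted to hydrolysis of the ketene acetal or to opening of ring C by expulsion of O1. Aromatisation may also stall at the bromo-diene stage, or the cis centre C3 may epimerise during HBr loss. The fallback uses known chemistry, sets out from 17 and comes back at 31. 5-Fluorobenzene-1,3-diol is benzylated (BnBr, K2CO3, DMF) to 1,3-bis(benzyloxy)-5-fluorobenzene F1. NBS bromination para to one ether gives 1,5-bis(benzyloxy)-2-bromo-3-fluorobenzene F2. Bromine–lithium exchange (n-BuLi, THF, −78 °C) and addition of two equivalents of the aryllithium, one to each lactone carbonyl of 17, gives the bis(aryl ketone) diol (2S,3S)-1,4-bis[2,4-bis(benzyloxy)-6-fluorophenyl]-3-[(R)-[4-(benzyloxy)phenyl](hydroxy)methyl]-2-[(S)-hydroxy(4-methoxyphenyl)methyl]butane-1,4-dione F3. K2CO3 in DMF then closes both rings C by intramolecular nucleophilic aromatic substitution of fluoride, with retention at C2 and C2'', to the penta-O-benzyl biflavanone F4. BCl3 with pentamethylbenzene removes all five benzyl groups and gives 31.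

2. Step 9. The bis-lactol may not funnel into the 6-endo manifold (dehydration to alkynyl dihydrofurans instead), or C3/C3' may epimerise or the β-hydroxy ketones undergo retro-aldol cleavage while the free ynones are exposed to the amine. The fallback sets out from 17 and comes back at 21. Aminolysis of both lactones with Me2AlN(OMe)Me (from AlMe3 and MeNHOMe·HCl) gives the bis(Weinreb amide) diol (2S,3S)-3-[(R)-[4-(benzyloxy)phenyl](hydroxy)methyl]-2-[(S)-hydroxy(4-methoxyphenyl)methyl]-N1,N4-dimethoxy-N1,N4-dimethylbutanediamide F5. TESOTf and 2,6-lutidine give its bis(triethylsilyl) ether F6. Ethynylmagnesium bromide then gives the bis(terminal ynone) bis(triethylsilyl) ether F7. Diethylamine converts it into the bis-enaminone bis(triethylsilyl) ether F8 while both hydroxyls are still masked, so no lactol can form. Aqueous TFA removes the silyl groups and closes both pyranones to 21.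

3. Step 6. Enolisation of the congested imide may be slow or the boron reagent may be tied up by the first imide, and the electron-rich aldehyde may give low conversion or eroded facial control next to the existing centre. The fallback sets out from 9 and comes back at 17. The acid is coupled (EDC·HCl, DMAP) with (S)-4-benzyl-1,3-thiazolidine-2-thione to the N-acyl thiazolidinethione F9. Its chlorotitanium enolate (TiCl4, i-Pr2NEt, N-methylpyrrolidinone, CH2Cl2, −78 to 0 °C; Crimmins syn-aldol) reacts with 13 to give the thioimide syn-aldol adduct F10. HF·pyridine followed by Et3N/DMAP expels the thiazolidinethione and the oxazolidinone and gives 17.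

**Further compounds**

F1 | step 14 | 1,3-bis(benzyloxy)-5-fluorobenzene | Fc1cc(OCc2ccccc2)cc(OCc2ccccc2)c1
F2 | step 14 | 1,5-bis(benzyloxy)-2-bromo-3-fluorobenzene | Fc1cc(OCc2ccccc2)cc(OCc2ccccc2)c1Br
F3 | step 14 | (2S,3S)-1,4-bis[2,4-bis(benzyloxy)-6-fluorophenyl]-3-[(R)-[4-(benzyloxy)phenyl](hydroxy)methyl]-2-[(S)-hydroxy(4-methoxyphenyl)methyl]butane-1,4-dione | COc1ccc([C@@H](O)[C@@H](C(=O)c2c(F)cc(OCc3ccccc3)cc2OCc2ccccc2)[C@@H]([C@@H](O)c2ccc(OCc3ccccc3)cc2)C(=O)c2c(F)cc(OCc3ccccc3)cc2OCc2ccccc2)cc1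
F4 | step 14 | (2S,3S)-5,7-bis(benzyloxy)-3-[(2R,3S)-5,7-bis(benzyloxy)-2-[4-(benzyloxy)phenyl]-4-oxochroman-3-yl]-2-(4-methoxyphenyl)chroman-4-one | COc1ccc([C@H]2Oc3cc(OCc4ccccc4)cc(OCc4ccccc4)c3C(=O)[C@H]2[C@@H]2C(=O)c3c(OCc4ccccc4)cc(OCc4ccccc4)cc3O[C@H]2c2ccc(OCc3ccccc3)cc2)cc1
F5 | step 9 | (2S,3S)-3-[(R)-[4-(benzyloxy)phenyl](hydroxy)methyl]-2-[(S)-hydroxy(4-methoxyphenyl)methyl]-N1,N4-dimethoxy-N1,N4-dimethylbutanediamide | COc1ccc([C@@H](O)[C@@H](C(=O)N(C)OC)[C@@H]([C@@H](O)c2ccc(OCc3ccccc3)cc2)C(=O)N(C)OC)cc1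
F6 | step 9 | bis(triethylsilyl) ether of F5 | COc1ccc([C@@H](O[Si](CC)(CC)CC)[C@@H](C(=O)N(C)OC)[C@@H]([C@@H](O[Si](CC)(CC)CC)c2ccc(OCc3ccccc3)cc2)C(=O)N(C)OC)cc1
F7 | step 9 | (4S,5S)-5-[(R)-[4-(benzyloxy)phenyl](triethylsilyloxy)methyl]-4-[(S)-(4-methoxyphenyl)(triethylsilyloxy)methyl]octa-1,7-diyne-3,6-dione | COc1ccc([C@@H](O[Si](CC)(CC)CC)[C@@H](C(=O)C#C)[C@@H]([C@@H](O[Si](CC)(CC)CC)c2ccc(OCc3ccccc3)cc2)C(=O)C#C)cc1
F8 | step 9 | (1E,4S,5S,7E)-5-[(R)-[4-(benzyloxy)phenyl](triethylsilyloxy)methyl]-1,8-bis(diethylamino)-4-[(S)-(4-methoxyphenyl)(triethylsilyloxy)methyl]octa-1,7-diene-3,6-dione | COc1ccc([C@@H](O[Si](CC)(CC)CC)[C@@H](C(=O)/C=C/N(CC)CC)[C@@H]([C@@H](O[Si](CC)(CC)CC)c2ccc(OCc3ccccc3)cc2)C(=O)/C=C/N(CC)CC)cc1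
F9 | step 6 | (R)-4-benzyl-3-[(2S,3R)-2-{2-[(S)-4-benzyl-2-thioxo-1,3-thiazolidin-3-yl]-2-oxoethyl}-3-[4-(benzyloxy)phenyl]-3-[(tert-butyldimethylsilyl)oxy]propanoyl]-1,3-oxazolidin-2-one | O=C(C[C@@H]([C@@H](O[Si](C)(C)C(C)(C)C)c1ccc(OCc2ccccc2)cc1)C(=O)N1[C@H](Cc2ccccc2)COC1=O)N1[C@@H](Cc2ccccc2)CSC1=S
F10 | step 6 | thioimide analogue of 14 (syn-aldol adduct of F9 with 13; (S)-4-benzyl-2-thioxo-1,3-thiazolidin-3-yl in place of the (S)-oxazolidinone) | COc1ccc([C@@H](O)[C@@H](C(=O)N2[C@@H](Cc3ccccc3)CSC2=S)[C@@H]([C@@H](O[Si](C)(C)C(C)(C)C)c2ccc(OCc3ccccc3)cc2)C(=O)N2[C@H](Cc3ccccc3)COC2=O)cc1
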